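The earlier runs and the new flask were computed for substances that don't exist, noise included.

The pitfall I had to watch in these four flasks was to carry delta's climb up the temperature scale and forget that a recipe has a purse as well as a clock.

| setting | theta | delta | gamma | Friday's | Saturday's | Sunday's | Wednesday's |
|---|---|---|---|---|---|---|---|
| substrate | 0.10 M | 0.10 M | 0.10 M | 0.10 M | 0.10 M | 0.10 M | 0.10 M |
| second reagent | 0.13 M | 0.20 M | 0.090 M | 0.0900 M | 0.0900 M | 0.0900 M | 0.0900 M |
| third reagent | 0.30 M | 0.30 M | 0.15 M | 0.300 M | 0.300 M | 0.300 M | 0.300 M |
| gas | 38 mM (held) | 38 mM (held) | 38 mM (held) | 38 mM (held) | 38 mM (held) | 38 mM (held) | 38 mM (held) |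
| temperature | −18 °C | 32 °C | −18 °C | 20 °C | −10 °C | 50 °C | −40 °C |
| remark | run made earlier | run made earlier | run made earlier |  |  |  |  |
| time |  |  |  | 4.0 d | 4.0 d | 4.0 d | 4.0 d |

theta run (percent of the substrate charged): time / d: target / % = 1.67: 0; 3.00: 0; 5.00: 0.3; 10.0: 0.1; 20.0: 0

delta run (percent of the substrate charged): time / h: target / % = 3.00: 0.5; 6.00: 0.6; 12.0: 2.6; 20.0: 7.7; 40.0: 15.0

gamma run (percent of the substrate charged): time / d: target / % = 1.67: 0.4; 5.00: 0; 10.0: 0.1; 15.0: 0; 20.0: 0.3

(standard deviation of a reading: 0.5 percentage points)

* the flask with the highest amount of target, in percent of the substrate charged ("all alike" if they lie within 1.5 percentage points) (Friday's / Saturday's / Sunday's / Wednesday's / all alike)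
* final target, as a percentage of the substrate charged, in Friday's
* final target, as a percentage of the substrate charged, in Saturday's
* final target, as a percentage of the substrate charged, in Sunday's
* final target, as a percentage of the substrate charged, in Wednesday's

- the analysis behind the earlier runs scatters by 0.5 percentage points, standard deviation
- at the start none of the gas is in solution

Theta and gamma, at −18 °C, stayed within the scatter of 0.5 percentage points over 20.0 d, so I expected little from Saturday's and Wednesday's, the two cold flasks. Delta at 32 °C read 0.6% at 6.00 h and 15.0% at 40.0 h, so I took target to stand some way down a chain. But delta carried twice the second reagent of the new flasks, so my first answer, delta's slope scaled by temperature, had to go round once more. I assumed that each substrate takes up one second reagent on its way to target, and in the new flasks the charges then gave 90.0%: this is the budget, the second reagent charged as a fraction of the substrate charged. On that assumption I committed to a ceiling for Sunday's target, the budget less whatever second reagent went elsewhere.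

The forecast put Sunday's first at 30%, with a range of 12% to 65%, Friday's at 4%, Saturday's at 0.1% and Wednesday's at 0%, saying “the slowdown caps the yield”.

Sunday's gave the most, 21.2%, with Friday's at 12.3%, Saturday's at 0.0101% and Wednesday's at 0%.

    substrate + coupling partner → intermediate A (k = 2.30 M⁻¹ h⁻¹, Ea = 64.0 kJ mol⁻¹)
    second reagent + intermediate A → intermediate B (k = 0.0850 M⁻¹ h⁻¹, Ea = 75.0 kJ mol⁻¹)
    third reagent + intermediate B → target (k = 0.170 M⁻¹ h⁻¹, Ea = 85.0 kJ mol⁻¹)
    substrate + second reagent → side product (k = 0.640 M⁻¹ h⁻¹, Ea = 72.0 kJ mol⁻¹)
    coupling partner ⇌ dormant form (K = 1.70, k = 0.0290 h⁻¹, Ea = 108 kJ mol⁻¹, ΔH = −56.0 kJ mol⁻¹)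
    gas ⇌ coupling partner, rate k6*(csat - [coupling partner]) (kL = 0.520 h⁻¹)
    (constants at 20 °C)

The main reason for the shortfall in Sunday's was the conversion of substrate and second reagent into side product: with that step taken away, Sunday's gave 86.9%, inside the budget of 90.0%. As run, Sunday's put 66.7% of the substrate charge into side product, which left 23.3% for target, and after 40.0 d it held 23.3%. A neighbour flask, the same as Sunday's except for its second reagent, charged at 36.0% of the substrate, had 0% of that reagent left at 4.00 d and 32.7% as side product, which left 3.30%, and that flask held 3.30% of target.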